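Assumption: the SMILES of CNP0017937.0 has no stereocentre, and the diaryl ether has no hindered axis. The target is therefore achiral, and "single enantiomer" is read as the one compound drawn.

## Analysis of the target

Compound 10 is a diphenyl ether: two benzene rings, A and B, are joined only by the bridge oxygen between C1 of ring A and C1′ of ring B, and there is no further ring, no chain and no stereocentre. Ring A carries OMe at C2 and Br at C3 and C5, and ring B carries a free OH at C2′ and Br at C4′. In ring A both bromines stand ortho/para to the oxygen at C2 and meta to the bridge oxygen, so they must enter while O–C2 is a free phenol, and the methyl group must follow. In ring B the bromine stands para to the bridge oxygen and meta to the OH, so it cannot enter while that OH is free; in addition, the oxygens at C2 and C2′ are both ortho to the bridge, yet one must end as OMe and the other as OH. The bridge is a C(sp2)–O–C(sp2) bond between two halogenated rings, neither of which is an SNAr acceptor as it stands, and three C–Br bonds would compete in any copper or palladium coupling. The sensitive groups are the C–Br bonds (reducing metals, organolithiums, hydrogenolysis) and the free phenol (oxidants). The plan rests on one feature of ring A: C2 bears oxygen and all three carbons ortho and para to it are substituted, C1 by the bridge oxygen and C3 and C5 by bromine, which is the reactivity map of a cyclohexanone (C2 the carbonyl carbon, C1 an α-carbon open to SN2, C3 the α′-carbon, C5 the para carbon of the phenol set free by aromatisation). Ring A is therefore treated as a cyclohexanone in disguise, and the diaryl ether bond as an alkyl aryl ether bond that becomes aromatic later.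

## Retrosynthetic reasoning

**10 to 8, bond C2′–O.** The free OH of ring B is traced back through aryl formate 9 to the formyl group of aldehyde 8. The forward reaction is a Baeyer–Villiger oxidation with cleavage of the formate. A formyl carbon at C2′ solves three problems at once. While it is present the molecule has only one phenolic oxygen, so OMe versus OH needs no protecting group. It also deactivates ring B towards electrophiles, and it makes the phenoxide of the ring B building block a weak base. The forward step must make the aryl group migrate rather than hydrogen, and the ortho ether oxygen supports this.

**8 to 7, bond O–CH3.** The methyl group is removed next. The oxygen at C2 must be a free phenol when C3 and C5 are brominated, because the methyl ether would not direct both bromines reliably. The forward reaction is a simple O-methylation of the only OH in 7.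

**7 to 3, bonds C3–Br and C5–Br and the aromatic sextet of ring A (key step).** Both ring A bromines are removed, and ring A is taken back through phenol 6, bromo enone 5 and dibromo ketone 4 to the saturated ketone of 3. This cut turns the hardest bond of the target, the aryl–O–aryl bridge, into an ordinary secondary alkyl aryl ether α to a carbonyl group. It also removes two of the three halogens. In one flask the forward reaction must dehydrogenate the ring twice by α-bromination and dehydrobromination, and then load the new phenol at its only free ortho and para positions. The precursor 3 has one aromatic ring and one bromine, whereas the product 7 has the complete carbon–oxygen–bromine skeleton.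

**3 to 1 and 2, bond C1–O.** With C1 now sp3 and next to a carbonyl group, the bridge is cut as an SN2 bond between the phenol oxygen of 1 and the α-carbon of 2. The oxygen is assigned to ring B because in 1 it already sits para to the bromine and ortho to the latent OH, so the regiochemistry of ring B is bought, not made. Both partners are cheap commercial compounds, and no metal and no activated arene is needed.

## Alternatives that were turned down

Alternative 1: the textbook cut, bridge O–C1′ as a C(sp2)–O bond.
- **Forward key step:** an SNAr of the phenoxide of 3,5-dibromo-2-methoxyphenol A1 on 5-bromo-2-fluorobenzaldehyde A2. This gives 8 directly and is followed by step 4. Ullmann and iodonium variants belong to the same cut.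
- **Access to A1:** A1 has its bromines meta to the free OH and ortho/para to the OMe, so it cannot come from direct bromination of its bromine-free parent. It must instead be built from 3,5-dibromosalicylaldehyde A3 by methylation, Baeyer–Villiger oxidation and hydrolysis. A route through A3 therefore runs the aldehyde-to-phenol sequence twice and is longer.
- **The coupling itself:** the phenoxide of A1 is weak and calls for hot, basic conditions, and a copper or palladium version cannot tell the C–Br bonds apart.
- **Leanest variant:** catechol A4 is coupled with A2 to give 6, followed by dibromination, which equals the present route in length. A4 is an oxidation-prone, doubly nucleophilic partner, so double arylation is a risk. The aryl–oxygen bond is still forced head-on, and A2 is an arene bought only for its leaving group. This variant simplifies nothing and was kept only as the conservative benchmark.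

Alternative 2: the biomimetic cut, bridge O–C1 by oxidative C–H/O–H cross-coupling of two bromophenol monomers.
- **Forward key step:** a one-electron oxidation (anodic or chemical) of a mixture of 2,4-dibromophenol A5 and 4-bromocatechol A6. This would give 2,4-dibromo-6-(4-bromo-2-hydroxyphenoxy)phenol A8, and methylation of the more acidic OH of A8 would follow.
- **Wrong partner oxidised:** A6 is oxidised far more easily than A5 and goes to 4-bromo-1,2-benzoquinone A7. A7 is electrophilic at its ring carbons and not at oxygen, so the phenoxide of A5 would give a trioxygenated ring.
- **Self-coupling:** the radical of A5 carries spin at O, C2, C4 and C6 and couples with itself through C–C, C–O and ipso (bromine-loss) modes.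
- **Over-oxidation:** A8 is easier to oxidise than A5 and would be consumed as it forms. Nothing in the substrates replaces the enzyme pocket.
- **Final methylation:** it must distinguish two phenols whose acidities differ only modestly.
- **Verdict:** the route has two steps on paper but three unsolved selectivities.

Alternative 3: all three C–Br bonds last, on a symmetrical bromine-free ether.
- **Forward key step:** 2,2′-oxydiphenol A9 would be desymmetrised to 2-(2-hydroxyphenoxy)phenyl acetate A10. The key step would be the tribromination of A10 to 5-bromo-2-(3,5-dibromo-2-hydroxyphenoxy)phenyl acetate A11. Methylation and deacetylation of A11 would follow.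
- **Access to A9:** A9 is itself a diaryl ether and no commodity. It needs a copper-mediated coupling of two anisole-type partners and a double demethylation, so the hard bond is not avoided.
- **Desymmetrisation:** the monoacetylation to A10 is statistical.
- **Third bromination:** it must occur para to a weakly donating aryloxy group and meta to an acyloxy group, and it is orders of magnitude slower than the first two.
- **Acyl migration:** in A11 the acetyl group can migrate between the two ortho oxygens under the basic methylation, which would scramble OMe and OH.
- **Step count:** about seven steps.

Key step: step 2

## Route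

Step 1
Reactants: 1 5-bromosalicylaldehyde (5-bromo-2-hydroxybenzaldehyde); 2 2-chlorocyclohexanone (racemic)
Product: 3 5-bromo-2-[(2-oxocyclohexyl)oxy]benzaldehyde (racemic)
Conditions: K2CO3 (1.1 equiv), DMF, 60–70 °C
Reagents that add atoms: none
Why: Williamson ether synthesis at an α-halo ketone, where the neighbouring carbonyl group accelerates SN2 at the secondary carbon. The phenoxide of 1 (ortho formyl, para bromine) is a weak base, which should keep Favorskii contraction of 2 and enolate chemistry of 3 (intramolecular aldol onto CHO, the first stage of a Rap–Stoermer reaction) slow. The new stereocentre is formed racemic and is erased in step 2.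

Step 2
Reactants: 3 5-bromo-2-[(2-oxocyclohexyl)oxy]benzaldehyde
Product: 7 5-bromo-2-(3,5-dibromo-2-hydroxyphenoxy)benzaldehyde, via dibromo ketone 4 (not isolated), via bromo enone 5 (not isolated), via phenol 6 (not isolated)
Conditions: Br2 (4.1 equiv, slow addition), HBr (cat.), glacial AcOH, 20 → 90 °C, dark; aq NaHSO3 work-up
Reagents that add atoms: bromine, BrBr
Why: Acid-catalysed enolisation of 3 towards both α-carbons and capture of the enols by bromine should give dibromo ketone 4; at 85–90 °C the tertiary C–Br bond next to the aryloxy oxygen ionises with oxocarbenium assistance and loses a proton to give bromo enone 5, which loses its second hydrogen bromide across C3–C4 of ring A, and the resulting cyclohexadienone tautomerises to phenol 6. Phenol 6 is by far the most nucleophilic species in the flask and takes up the last two equivalents of bromine at C3 and C5 of ring A, the only free ortho and para positions of the new OH, since the second ortho position (C1) holds the bridge oxygen. The closest known reaction type is the halogenation–dehydrohalogenation aromatisation of cyclohexanones and cyclohexenones to phenols and halophenols, joined here to an ordinary phenol bromination in the same flask. No ring is closed and no stereocentre is set: the six-membered carbocycle is already there and is aromatised, and the stereocentres of 3, 4 and 5 are erased. Site selectivity is secured by the substrate: ring B carries CHO and Br and, after aromatisation, only a weakly donating aryloxy group, and C4 and C6 of ring A are meta to the OH, so that bromination should stop at 7. α-Bromination is reversible in HBr/AcOH, so sp3-bound bromine in a wrong place or number is given back and drains into the aromatic sink, and every order of the single events converges on 7. Slow addition keeps free bromine low, which holds back addition to the enol ether C=C of 5 (a process of higher order in bromine), while enol and phenol bromination stay fast. Water-free acetic acid in the dark keeps the formyl group from oxidation and the alkyl and vinyl ether stages from hydrolysis.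

Step 3
Reactants: 7 5-bromo-2-(3,5-dibromo-2-hydroxyphenoxy)benzaldehyde
Product: 8 5-bromo-2-(3,5-dibromo-2-methoxyphenoxy)benzaldehyde
Conditions: MeI (1.5 equiv), K2CO3 (1.5 equiv), DMF, 25 °C
Reagents that add atoms: iodomethane, CI
Why: Williamson O-methylation of an acidic ortho,para-dibromophenol. It is the only OH in the molecule because the second oxygen of the target is still a formyl carbon, so no chemoselectivity is asked for. The aldehyde, the ether and the C–Br bonds are inert to these conditions.

Step 4
Reactants: 8 5-bromo-2-(3,5-dibromo-2-methoxyphenoxy)benzaldehyde
Product: 10 5-bromo-2-(3,5-dibromo-2-methoxyphenoxy)phenol, via aryl formate 9 (not isolated)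
Conditions: mCPBA (1.4 equiv), CH2Cl2, 25 → 40 °C; then K2CO3 (cat.), MeOH, 25 °C
Reagents that add atoms: 3-chloroperoxybenzoic acid (mCPBA), O=C(OO)c1cccc(Cl)c1
Why: Baeyer–Villiger oxidation of an ortho-aryloxybenzaldehyde. In the Criegee adduct the aryl group, enriched by the ortho ether oxygen, should migrate in preference to hydrogen and give formate 9, which catalytic carbonate in methanol transesterifies to the free phenol. The OMe group, the bridge and the three C–Br bonds are untouched.

## Compound list

1 | 5-bromosalicylaldehyde (5-bromo-2-hydroxybenzaldehyde) | O=Cc1cc(Br)ccc1O | starting material
2 | 2-chlorocyclohexanone (racemic) | O=C1CCCCC1Cl | starting material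
3 | 5-bromo-2-[(2-oxocyclohexyl)oxy]benzaldehyde (racemic) | O=Cc1cc(Br)ccc1OC1CCCCC1=O | intermediate
4 | 5-bromo-2-[(1,3-dibromo-2-oxocyclohexyl)oxy]benzaldehyde (mixture of racemic diastereomers, not isolated) | O=Cc1cc(Br)ccc1OC1(Br)CCCC(Br)C1=O | intermediate
5 | 5-bromo-2-[(5-bromo-6-oxocyclohex-1-en-1-yl)oxy]benzaldehyde (racemic, not isolated) | O=Cc1cc(Br)ccc1OC1=CCCC(Br)C1=O | intermediate
6 | 5-bromo-2-(2-hydroxyphenoxy)benzaldehyde (not isolated) | O=Cc1cc(Br)ccc1Oc1ccccc1O | intermediate
7 | 5-bromo-2-(3,5-dibromo-2-hydroxyphenoxy)benzaldehyde | O=Cc1cc(Br)ccc1Oc1cc(Br)cc(Br)c1O | intermediate
8 | 5-bromo-2-(3,5-dibromo-2-methoxyphenoxy)benzaldehyde | O=Cc1cc(Br)ccc1Oc1cc(Br)cc(Br)c1OC | intermediate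
9 | 5-bromo-2-(3,5-dibromo-2-methoxyphenoxy)phenyl formate (not isolated) | O=COc1cc(Br)ccc1Oc1cc(Br)cc(Br)c1OC | intermediate
10 | 5-bromo-2-(3,5-dibromo-2-methoxyphenoxy)phenol (CNP0017937.0, achiral) | COc1c(Br)cc(Br)cc1Oc1ccc(Br)cc1O | target

## Step count and least certain steps

Total step count: 4. Longest linear sequence: 4 (steps 1 to 4).

**Step 2 (key step).** Three processes are most likely to spoil it.
- Bromine may add across the enol ether double bond at the stage of 5 and re-eliminate, which would place a further bromine at C6 of ring A.
- The alkyl or vinyl ether bond may be cleaved by acid before ring A is aromatic, because the phenol of ring B is a good leaving group.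
- The reaction may stall at the polybromo ketone stage if the acid-promoted dehydrobromination is too slow.

The fallback separates aromatisation from bromination. From 3, a palladium(II)-catalysed aerobic dehydrogenation would be run (Pd(TFA)2, 2-(dimethylamino)pyridine, TsOH, O2, DMSO, 80 °C). This is a known way from cyclohexanones to phenols through two cycles of α-palladation and β-hydride elimination. It would give phenol 6 as an isolated compound with no halogen source and no hydrogen halide present. An ordinary dibromination (Br2, 2 equiv, AcOH, 20 °C) would then return to the route at 7. The phosphine-free, acidic and oxidising medium should leave the C–Br bond of ring B alone. This fallback makes no compound outside the compound list, hence the entry F0.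

**Step 1.** The phenoxide of 1 is a weak nucleophile, so the substitution may be slow enough for two side processes to intervene. One is base-induced loss of 2 by Favorskii contraction or dehydrochlorination. The other is intramolecular aldol addition of the enolate of 3 onto its own formyl group.

The fallback makes the C–O bond at the alcohol oxidation level, where no enolate can exist. From 1, opening of cyclohexene oxide F1 with the phenoxide (K2CO3 cat., DMF, 110 °C, anti opening) would give rac-trans-5-bromo-2-[(2-hydroxycyclohexyl)oxy]benzaldehyde F2. Oxidation of F2 with Dess–Martin periodinane in CH2Cl2 under non-basic conditions would return to the route at 3.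

**Step 4.** Hydrogen may migrate instead of the aryl group in the Criegee adduct, so that the aldehyde is oxidised to the acid level rather than to the formate. Ring B is only moderately electron-rich: bromine is meta to the migrating carbon, and the donor oxygen is shared with an electron-poor ring.

The fallback replaces the competing hydrogen by a methyl group, which migrates poorly. From 8, addition of MeMgBr (THF, −78 → 0 °C, too cold for bromine–magnesium exchange) would give 1-[5-bromo-2-(3,5-dibromo-2-methoxyphenoxy)phenyl]ethanol F3. Dess–Martin oxidation of F3 would give 1-[5-bromo-2-(3,5-dibromo-2-methoxyphenoxy)phenyl]ethanone F4. Baeyer–Villiger oxidation of F4 (mCPBA, TFA, CH2Cl2) would give 5-bromo-2-(3,5-dibromo-2-methoxyphenoxy)phenyl acetate F5. Methanolysis of F5 (K2CO3 cat., MeOH) would return to the route at 10.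

## Further compounds

F0 | step 2 | none | none
F1 | step 1 | cyclohexene oxide (7-oxabicyclo[4.1.0]heptane, meso, purchased) | C1CC[C@H]2[C@@H](C1)O2
F2 | step 1 | rac-trans-5-bromo-2-[(2-hydroxycyclohexyl)oxy]benzaldehyde (one enantiomer drawn) | O=Cc1cc(Br)ccc1O[C@@H]1CCCC[C@H]1O
F3 | step 4 | 1-[5-bromo-2-(3,5-dibromo-2-methoxyphenoxy)phenyl]ethanol (racemic) | CC(O)c1cc(Br)ccc1Oc1cc(Br)cc(Br)c1OC
F4 | step 4 | 1-[5-bromo-2-(3,5-dibromo-2-methoxyphenoxy)phenyl]ethanone | CC(=O)c1cc(Br)ccc1Oc1cc(Br)cc(Br)c1OC
F5 | step 4 | 5-bromo-2-(3,5-dibromo-2-methoxyphenoxy)phenyl acetate | CC(=O)Oc1cc(Br)ccc1Oc1cc(Br)cc(Br)c1OC
A1 | alternative 1 | 3,5-dibromo-2-methoxyphenol | COc1c(O)cc(Br)cc1Br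
A2 | alternative 1 | 5-bromo-2-fluorobenzaldehyde | O=Cc1cc(Br)ccc1F
A3 | alternative 1 | 3,5-dibromosalicylaldehyde | O=Cc1cc(Br)cc(Br)c1O
A4 | alternative 1 | catechol | Oc1ccccc1O
A5 | alternative 2 | 2,4-dibromophenol | Oc1ccc(Br)cc1Br
A6 | alternative 2 | 4-bromocatechol | Oc1ccc(Br)cc1O
A7 | alternative 2 | 4-bromo-1,2-benzoquinone | O=C1C=CC(Br)=CC1=O
A8 | alternative 2 | 2,4-dibromo-6-(4-bromo-2-hydroxyphenoxy)phenol | Oc1cc(Br)ccc1Oc1cc(Br)cc(Br)c1O
A9 | alternative 3 | 2,2′-oxydiphenol | Oc1ccccc1Oc1ccccc1O
A10 | alternative 3 | 2-(2-hydroxyphenoxy)phenyl acetate | CC(=O)Oc1ccccc1Oc1ccccc1O
A11 | alternative 3 | 5-bromo-2-(3,5-dibromo-2-hydroxyphenoxy)phenyl acetate | CC(=O)Oc1cc(Br)ccc1Oc1cc(Br)cc(Br)c1O
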